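**Retrosynthetic overview**

- Ring A positions are counted from the methoxy carbon (position 1) round to the acyl carbon (position 6). The strategy rests on position 4, which lies between the oxygens at positions 3 and 5 and is therefore the lithiation site of bis-MOM 5-methoxyresorcinol, and on the only stereocentre, chain carbon C5, bonded to it. C5–C4 is a two-carbon link between ring A and the unfunctionalised C3–C1 arylpropyl tail, so C5 and C4 can come from a vinylboron unit.
- Late disconnections: global MOM removal; chalcone ketone from the carbinol; the bond from ring A position 6 to the carbinol carbon from a ring A aryllithium (via the aryl iodide) and 4-(methoxymethoxy)cinnamaldehyde; the C5–C6 bond by a stereoretentive, E-selective selenium-mediated Zweifel-type alkenylation of a C5 boronate with (E)-styryllithium.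
- Key disconnection: the bond from ring A position 4 to C5 and the C3–C4 bond are made together in an enantioselective nickel-catalysed three-component coupling of the ring A aryllithium, vinylboronic acid pinacol ester and the 3-arylpropyl iodide.
- No ring is formed anywhere in the route: all four benzene rings are purchased. MOM is the only protecting group (five in all, removed together at the end).

Key step: step 4

Remark 1: the ligand antipode that gives the (S)-boronate cannot be predicted with confidence for an aryl group with two ortho substituents. Both antipodes of the diamine are available, and the one that gives the (S) product in a first trial is used.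

Remark 2: the two free positions of ring A after the alkenylation (positions 2 and 6) are exchanged by rotation about the bond from ring A to C5, so mono-iodination at either gives the same compound.

**Route**

Step 1
Reactants: 1 5-methoxyresorcinol
Product: 2 1-methoxy-3,5-bis(methoxymethoxy)benzene
Conditions: MOMCl (2.5 equiv), i-Pr2NEt, CH2Cl2, 0 °C → rt
Reagents that add atoms: chloromethyl methyl ether (MOMCl), COCCl
Why: Williamson-type MOM protection of both phenols with the reactive α-chloro ether under amine base; the methyl ether is inert.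

Step 2
Reactants: 3 3-(4-hydroxyphenyl)propan-1-ol
Product: 4 4-(3-iodopropyl)phenol
Conditions: PPh3, I2, imidazole, CH2Cl2, 0 °C → rt
Reagents that add atoms: iodine, II
Why: Appel-type iodination activates only the primary aliphatic alcohol as its alkoxyphosphonium salt for SN2 displacement by iodide; a phenol cannot be displaced in this way.

Step 3
Reactants: 4 4-(3-iodopropyl)phenol
Product: 5 1-(3-iodopropyl)-4-(methoxymethoxy)benzene
Conditions: MOMCl, i-Pr2NEt, CH2Cl2, 0 °C → rt
Reagents that add atoms: chloromethyl methyl ether (MOMCl), COCCl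
Why: MOM protection of the phenol under hindered amine base, the very reactive MOMCl outcompeting any phenoxide alkylation by the primary iodide.

Step 4
Reactants: 2 1-methoxy-3,5-bis(methoxymethoxy)benzene; 6 vinylboronic acid pinacol ester; 5 1-(3-iodopropyl)-4-(methoxymethoxy)benzene
Product: 9 (S)-2-{1-[4-methoxy-2,6-bis(methoxymethoxy)phenyl]-5-[4-(methoxymethoxy)phenyl]pentyl}-4,4,5,5-tetramethyl-1,3,2-dioxaborolane, via aryllithium 7 (not isolated), via vinyl boronate complex 8 (not isolated)
Conditions: 2 (1.05 equiv), n-BuLi (1.0 equiv), THF, 0 °C; 6, 0 °C → rt; then NiBr2(dme) (10 mol%), chiral N,N′-dimethyl-1,2-diphenylethane-1,2-diamine (13 mol%, antipode per remark 1), 5, THF/DMSO, rt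
Reagents that add atoms: none
Why: Directed ortho-lithiation of 2 at the carbon between the two MOM ethers gives 7, which adds to the vacant boron orbital of 6 to form the four-coordinate vinyl boronate 8. An alkylnickel species formed from iodide 5 and the low-valent nickel–diamine catalyst (generated in situ from the divalent nickel salt) binds the vinyl group of 8 and triggers a 1,2-metalate shift in which ring A moves from boron to the boron-bearing carbon anti to nickel while the terminal carbon bonds to nickel; C(sp3)–C(sp3) reductive elimination then forms the C3–C4 bond, the direct precedent being nickel-catalysed enantioselective conjunctive cross-coupling of aryllithium-derived vinylboron ate complexes with unactivated primary alkyl iodides. No ring is closed; the two skeletal bonds formed are the bond from ring A position 4 to C5 and the C3–C4 bond. The single stereocentre C5 is set by the chiral diamine on nickel, which selects the enantioface of the bound vinyl boronate during the shift, and it is kept because a benzylic pinacol boronate does not ionise on this electron-rich ring as a halide or alcohol would. The step needs the catalysed shift to outrun racemic radical-chain addition, which the choice of an unactivated primary iodide (a poor chain carrier) secures, and it needs the right ring A regiochemistry, which the two flanking MOM ethers secure at the lithiation stage. The open point is the rate of ate-complex formation and of migration for an aryl group with two ortho substituents.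

Step 5
Reactants: 10 4-hydroxybenzaldehyde
Product: 11 4-(methoxymethoxy)benzaldehyde
Conditions: MOMCl, i-Pr2NEt, CH2Cl2, 0 °C → rt
Reagents that add atoms: chloromethyl methyl ether (MOMCl), COCCl
Why: Standard MOM protection of a phenol; the aldehyde does not react with the chloro ether under amine base.

Step 6
Reactants: 11 4-(methoxymethoxy)benzaldehyde
Product: 12 (E)-1-(2-iodoethenyl)-4-(methoxymethoxy)benzene
Conditions: CrCl2 (6 equiv), CHI3 (2 equiv), THF, 0 °C → rt, dark
Reagents that add atoms: iodoform, IC(I)I
Why: Takai olefination, in which the geminal dichromium species made from iodoform and divalent chromium adds to the aldehyde and eliminates to the vinyl iodide, aryl aldehydes giving high E selectivity; the aryl MOM ether is inert.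

Step 7
Reactants: 12 (E)-1-(2-iodoethenyl)-4-(methoxymethoxy)benzene; 9 (S)-benzylic pinacol boronate
Product: 17 5-methoxy-1,3-bis(methoxymethoxy)-2-{(1E,3R)-1,7-bis[4-(methoxymethoxy)phenyl]hept-1-en-3-yl}benzene, via styryllithium 13 (not isolated), via alkenyl boronate complex 14 (not isolated), via beta-seleno boronic ester 15 (not isolated), via selenoxide 16 (not isolated)
Conditions: 12, t-BuLi (2 equiv per 12), THF, −78 °C; 9, −78 °C; PhSeCl, −78 °C; mCPBA, −45 °C → rt
Reagents that add atoms: none
Why: Selenium-mediated Zweifel-type olefination, in which iodine–lithium exchange gives the configurationally stable E-styryllithium that adds to boron, PhSeCl forms a seleniranium ion opened by anti 1,2-migration of C5 from boron with retention at C5, and oxidation to the selenoxide triggers syn elimination of boron and selenium, so that anti addition followed by syn elimination returns the E alkene (the C5 descriptor changes from S to R only because vinyl outranks the alkyl chain where boron did not).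

Step 8
Reactants: 17 (R,E)-alkene
Product: 18 2-iodo-1-methoxy-3,5-bis(methoxymethoxy)-4-{(1E,3R)-1,7-bis[4-(methoxymethoxy)phenyl]hept-1-en-3-yl}benzene
Conditions: NIS (1.0 equiv), DMF, 0 °C, dark
Reagents that add atoms: N-iodosuccinimide, O=C1CCC(=O)N1I
Why: Electrophilic aromatic iodination at position 6 of the trioxygenated ring A, by far the most nucleophilic site (position 2 is equivalent, remark 2), under neutral conditions in which the styrene has no irreversible pathway without an added nucleophile and the MOM ethers are stable.

Step 9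
Reactants: 11 4-(methoxymethoxy)benzaldehyde
Product: 19 (E)-3-[4-(methoxymethoxy)phenyl]prop-2-enal
Conditions: Ph3P=CHCHO (1.1 equiv), toluene, 80 °C
Reagents that add atoms: (triphenylphosphoranylidene)acetaldehyde, O=CC=P(c1ccccc1)(c1ccccc1)c1ccccc1
Why: Wittig reaction with the stabilised formylmethylene ylide gives the E-enal, and the product enal is less electrophilic than the aryl aldehyde, so a second homologation is slow.

Step 10
Reactants: 18 ring A iodide; 19 (E)-3-[4-(methoxymethoxy)phenyl]prop-2-enal
Product: 21 (2E)-1-{3-[(1E,3R)-1,7-bis[4-(methoxymethoxy)phenyl]hept-1-en-3-yl]-6-methoxy-2,4-bis(methoxymethoxy)phenyl}-3-[4-(methoxymethoxy)phenyl]prop-2-en-1-ol (both carbinol epimers), via aryllithium 20 (not isolated)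
Conditions: t-BuLi (2.0 equiv), THF, −78 °C, 10 min; then 19, −78 °C; aq NH4Cl
Reagents that add atoms: none
Why: Iodine–lithium exchange at −78 °C is much faster than deprotonation of the doubly activated C5–H, and the aryllithium adds 1,2 to the non-enolisable enal; the new carbinol centre is uncontrolled and is removed in step 11.

Step 11
Reactants: 21 bis-allylic/benzylic alcohol
Product: 22 (2E)-1-{3-[(1E,3R)-1,7-bis[4-(methoxymethoxy)phenyl]hept-1-en-3-yl]-6-methoxy-2,4-bis(methoxymethoxy)phenyl}-3-[4-(methoxymethoxy)phenyl]prop-2-en-1-one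
Conditions: MnO2 (activated, excess), CH2Cl2, rt
Reagents that add atoms: none
Why: MnO2 oxidation of a doubly activated (benzylic and allylic) alcohol to the chalcone ketone under neutral conditions that spare the MOM ethers and both alkenes.

Step 12
Reactants: 22 penta-MOM chalcone
Product: 23 (2E)-1-{2,4-dihydroxy-3-[(1E,3R)-1,7-bis(4-hydroxyphenyl)hept-1-en-3-yl]-6-methoxyphenyl}-3-(4-hydroxyphenyl)prop-2-en-1-one
Conditions: HCl (3 M aq, to about pH 1), MeOH/THF, rt
Reagents that add atoms: none
Why: Acid-catalysed transacetalisation of the five aryl MOM ethers in methanol, run in dilute acid at room temperature because 2′-hydroxy-6′-methoxychalcones are expected to survive such conditions without closing to the flavanone, and C5 is neither enolisable nor ionisable under them.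

**Compound list**

1 | 5-methoxyresorcinol | COc1cc(O)cc(O)c1 | starting material
2 | 1-methoxy-3,5-bis(methoxymethoxy)benzene | COc1cc(OCOC)cc(OCOC)c1 | intermediate
3 | 3-(4-hydroxyphenyl)propan-1-ol | OCCCc1ccc(O)cc1 | starting material
4 | 4-(3-iodopropyl)phenol | Oc1ccc(CCCI)cc1 | intermediate
5 | 1-(3-iodopropyl)-4-(methoxymethoxy)benzene | COCOc1ccc(CCCI)cc1 | intermediate
6 | vinylboronic acid pinacol ester | C=CB1OC(C)(C)C(C)(C)O1 | starting material
7 | [4-methoxy-2,6-bis(methoxymethoxy)phenyl]lithium | [Li]c1c(OCOC)cc(OC)cc1OCOC | intermediate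
8 | lithium [4-methoxy-2,6-bis(methoxymethoxy)phenyl](vinyl)(pinacolato)borate | [Li+].C=C[B-]1(OC(C)(C)C(C)(C)O1)c1c(OCOC)cc(OC)cc1OCOC | intermediate
9 | (S)-2-{1-[4-methoxy-2,6-bis(methoxymethoxy)phenyl]-5-[4-(methoxymethoxy)phenyl]pentyl}-4,4,5,5-tetramethyl-1,3,2-dioxaborolane | COc1cc(OCOC)c([C@@H](B2OC(C)(C)C(C)(C)O2)CCCCc2ccc(OCOC)cc2)c(OCOC)c1 | intermediate
10 | 4-hydroxybenzaldehyde | O=Cc1ccc(O)cc1 | starting material
11 | 4-(methoxymethoxy)benzaldehyde | COCOc1ccc(C=O)cc1 | intermediate
12 | (E)-1-(2-iodoethenyl)-4-(methoxymethoxy)benzene | COCOc1ccc(/C=C/I)cc1 | intermediate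
13 | (E)-2-[4-(methoxymethoxy)phenyl]ethenyllithium | COCOc1ccc(/C=C/[Li])cc1 | intermediate
14 | lithium (E)-styryl boronate complex of 9 (C5 configuration unchanged) | [Li+].COCOc1ccc(/C=C/[B-]2(OC(C)(C)C(C)(C)O2)[C@H](c2c(OCOC)cc(OC)cc2OCOC)CCCCc2ccc(OCOC)cc2)cc1 | intermediate
15 | beta-(phenylselanyl) boronic ester, anti adduct across C6–C7 (one of the two anti diastereomers shown; its C6,C7-bis-epimer forms alongside and converges on the same alkene) | COCOc1ccc(cc1)[C@H]([Se]c1ccccc1)[C@@H](B1OC(C)(C)C(C)(C)O1)[C@H](c1c(OCOC)cc(OC)cc1OCOC)CCCCc1ccc(OCOC)cc1 | intermediate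
16 | selenoxide of 15 (selenium configuration not defined) | COCOc1ccc(cc1)[C@H]([Se](=O)c1ccccc1)[C@@H](B1OC(C)(C)C(C)(C)O1)[C@H](c1c(OCOC)cc(OC)cc1OCOC)CCCCc1ccc(OCOC)cc1 | intermediate
17 | 5-methoxy-1,3-bis(methoxymethoxy)-2-{(1E,3R)-1,7-bis[4-(methoxymethoxy)phenyl]hept-1-en-3-yl}benzene | COc1cc(OCOC)c([C@@H](/C=C/c2ccc(OCOC)cc2)CCCCc2ccc(OCOC)cc2)c(OCOC)c1 | intermediate
18 | 2-iodo-1-methoxy-3,5-bis(methoxymethoxy)-4-{(1E,3R)-1,7-bis[4-(methoxymethoxy)phenyl]hept-1-en-3-yl}benzene | COc1cc(OCOC)c([C@@H](/C=C/c2ccc(OCOC)cc2)CCCCc2ccc(OCOC)cc2)c(OCOC)c1I | intermediate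
19 | (E)-3-[4-(methoxymethoxy)phenyl]prop-2-enal | COCOc1ccc(/C=C/C=O)cc1 | intermediate
20 | ring A aryllithium derived from 18 (lithium in place of iodine) | COc1cc(OCOC)c([C@@H](/C=C/c2ccc(OCOC)cc2)CCCCc2ccc(OCOC)cc2)c(OCOC)c1[Li] | intermediate
21 | (2E)-1-{3-[(1E,3R)-1,7-bis[4-(methoxymethoxy)phenyl]hept-1-en-3-yl]-6-methoxy-2,4-bis(methoxymethoxy)phenyl}-3-[4-(methoxymethoxy)phenyl]prop-2-en-1-ol (carbinol centre undefined) | COc1cc(OCOC)c([C@@H](/C=C/c2ccc(OCOC)cc2)CCCCc2ccc(OCOC)cc2)c(OCOC)c1C(O)/C=C/c1ccc(OCOC)cc1 | intermediate
22 | (2E)-1-{3-[(1E,3R)-1,7-bis[4-(methoxymethoxy)phenyl]hept-1-en-3-yl]-6-methoxy-2,4-bis(methoxymethoxy)phenyl}-3-[4-(methoxymethoxy)phenyl]prop-2-en-1-one | COc1cc(OCOC)c([C@@H](/C=C/c2ccc(OCOC)cc2)CCCCc2ccc(OCOC)cc2)c(OCOC)c1C(=O)/C=C/c1ccc(OCOC)cc1 | intermediate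
23 | (2E)-1-{2,4-dihydroxy-3-[(1E,3R)-1,7-bis(4-hydroxyphenyl)hept-1-en-3-yl]-6-methoxyphenyl}-3-(4-hydroxyphenyl)prop-2-en-1-one | COc1cc(O)c([C@@H](/C=C/c2ccc(O)cc2)CCCCc2ccc(O)cc2)c(O)c1C(=O)/C=C/c1ccc(O)cc1 | target

**Summary**

Total step count: 12. Longest linear sequence: 8 steps (from 3 through steps 2, 3, 4, 7, 8, 10, 11 and 12).

**Steps most likely to fail**

Step 4. The aryllithium with two ortho MOM ethers may add slowly to the vinylboronic ester, or the hindered ring may migrate too slowly on nickel. Reduction or homocoupling of the iodide, or the uncatalysed racemic radical addition, could then take over, and the enantioselectivity could be low.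

The fallback is a sparteine-mediated lithiation–borylation, which sets out from 2 and 5 and comes back at 9. Lithiation of 2 as in step 4 and trapping with 2-isopropoxy-4,4,5,5-tetramethyl-1,3,2-dioxaborolane would give 2-[4-methoxy-2,6-bis(methoxymethoxy)phenyl]-4,4,5,5-tetramethyl-1,3,2-dioxaborolane F1. Iodide 5 would alkylate the lithium enolate of tert-butyl acetate (LDA, THF/DMPU, −78 °C → rt) to give tert-butyl 5-[4-(methoxymethoxy)phenyl]pentanoate F2. LiAlH4 (THF, 0 °C) would give 5-[4-(methoxymethoxy)phenyl]pentan-1-ol F3. Mitsunobu esterification (2,4,6-triisopropylbenzoic acid, PPh3, DIAD, THF) would give 5-[4-(methoxymethoxy)phenyl]pentyl 2,4,6-triisopropylbenzoate F4. Deprotonation of this ester with s-BuLi/(+)-sparteine (Et2O, −78 °C) would give the configurationally stable (R)-1-lithio-5-[4-(methoxymethoxy)phenyl]pentyl 2,4,6-triisopropylbenzoate F5; by the usual course of this chemistry, (−)-sparteine removes the pro-S hydrogen and would lead to the wrong antipode. The aryl boronic ester would trap the organolithium with retention to give the lithium boronate complex F6. Warming would bring about 1,2-migration of ring A with inversion at carbon and loss of the benzoate, giving (S)-9.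

Step 7. Addition of the bulky styryllithium to the hindered secondary boronate may be incomplete or reversible. PhSeCl may then attack the electron-rich ring A, or the peracid may over-oxidise.

The fallback separates C–C bond formation from the control of alkene geometry. It sets out from 9 and 11 and comes back at 17. Excess vinylmagnesium bromide (THF, rt) would convert 9 into the bromomagnesium vinyl boronate complex F7. I2 in MeOH at −78 °C would give the beta-iodo boronic ester F8 by 1,2-migration of C5 with retention. NaOMe would eliminate it to 5-methoxy-1,3-bis(methoxymethoxy)-2-{(3R)-7-[4-(methoxymethoxy)phenyl]hept-1-en-3-yl}benzene F9 (a standard Zweifel vinylation, with no geometry to control). Wittig methylenation of 11 (Ph3PCH3Br, KOt-Bu, THF) would give 1-ethenyl-4-(methoxymethoxy)benzene F10. Cross-metathesis of the terminal alkene with an excess of this styrene would give the E alkene 17; it would use the second-generation Grubbs catalyst RuCl2(=CHPh)(PCy3)(H2IMes) in CH2Cl2 at 40 °C, with 1,4-benzoquinone added to suppress double-bond migration toward C5.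

Step 12. Protic acid may drive conjugate closure of the ring A hydroxyl ortho to the carbonyl onto the enone (flavanone formation). It may also drive addition of a ring A hydroxyl ortho to C5 to the protonated styrene (flavan formation), or leave the cleavage of the five ethers incomplete.

The fallback avoids protic acid. It sets out from 22 and comes back at 23. TMSOTf with 2,2′-bipyridyl in MeCN (0 °C → rt) would exchange each aryl MOM ether for a silyl ether under buffered Lewis-acidic conditions, giving the pentakis(trimethylsilyl) ether of the target, F11. Addition of water at room temperature would hydrolyse the five aryl silyl ethers to 23.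

**Further compounds**

F1 | step 4 | 2-[4-methoxy-2,6-bis(methoxymethoxy)phenyl]-4,4,5,5-tetramethyl-1,3,2-dioxaborolane | COc1cc(OCOC)c(B2OC(C)(C)C(C)(C)O2)c(OCOC)c1
F2 | step 4 | tert-butyl 5-[4-(methoxymethoxy)phenyl]pentanoate | COCOc1ccc(CCCCC(=O)OC(C)(C)C)cc1
F3 | step 4 | 5-[4-(methoxymethoxy)phenyl]pentan-1-ol | COCOc1ccc(CCCCCO)cc1
F4 | step 4 | 5-[4-(methoxymethoxy)phenyl]pentyl 2,4,6-triisopropylbenzoate | COCOc1ccc(CCCCCOC(=O)c2c(C(C)C)cc(C(C)C)cc2C(C)C)cc1
F5 | step 4 | (R)-1-lithio-5-[4-(methoxymethoxy)phenyl]pentyl 2,4,6-triisopropylbenzoate | [Li][C@@H](OC(=O)c1c(C(C)C)cc(C(C)C)cc1C(C)C)CCCCc1ccc(OCOC)cc1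
F6 | step 4 | lithium boronate complex of F1 and F5 | [Li+].COc1cc(OCOC)c([B-]2(OC(C)(C)C(C)(C)O2)[C@@H](OC(=O)c2c(C(C)C)cc(C(C)C)cc2C(C)C)CCCCc2ccc(OCOC)cc2)c(OCOC)c1
F7 | step 7 | bromomagnesium vinyl boronate complex of 9 | Br[Mg+].C=C[B-]1(OC(C)(C)C(C)(C)O1)[C@H](c1c(OCOC)cc(OC)cc1OCOC)CCCCc1ccc(OCOC)cc1
F8 | step 7 | beta-iodo boronic ester (boron-bearing carbon undefined) | ICC(B1OC(C)(C)C(C)(C)O1)[C@H](c1c(OCOC)cc(OC)cc1OCOC)CCCCc1ccc(OCOC)cc1
F9 | step 7 | 5-methoxy-1,3-bis(methoxymethoxy)-2-{(3R)-7-[4-(methoxymethoxy)phenyl]hept-1-en-3-yl}benzene | COc1cc(OCOC)c([C@@H](C=C)CCCCc2ccc(OCOC)cc2)c(OCOC)c1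
F10 | step 7 | 1-ethenyl-4-(methoxymethoxy)benzene | C=Cc1ccc(OCOC)cc1
F11 | step 12 | pentakis(trimethylsilyl) ether of the target | COc1cc(O[Si](C)(C)C)c([C@@H](/C=C/c2ccc(O[Si](C)(C)C)cc2)CCCCc2ccc(O[Si](C)(C)C)cc2)c(O[Si](C)(C)C)c1C(=O)/C=C/c1ccc(O[Si](C)(C)C)cc1
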